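The noon run was the flask I followed, and I counted how often its dissolved gas had turned over, taking one gas per product. My unit was the share of the starting material charged that one saturated solution holds, the filling f = c_sat/c_A = 9.60 %, where c_sat is the saturation concentration and c_A the charge. Product y then counts turnovers N:

N = y/f = 8.7 % / 9.60 % = 0.906 at 6.00 h

| setting | noon | midnight | flask |
|---|---|---|---|
| starting material | 0.050 M | 0.025 M | 0.050 M |
| gas phase | 4.8 mM (held) | 4.8 mM (held) | 4.8 mM (held) |
| remark | the very flask that is asked about, followed so far | run made earlier |  |
| time |  |  | 12 h |

- noon (time / h: product / %, starting material / %): 0.333: 0.8, 93.7; 1.00: 1.4, 89.0; 1.50: 1.2, 84.9; 2.50: 1.0, 80.6; 4.00: 5.2, 77.4; 5.00: 7.0, 77.2; 6.00: 8.7, 74.4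
- midnight (time / h: product / %, starting material / %): 1.00: 3.9, 89.8; 1.33: 1.0, 85.5; 2.00: 3.5, 83.6; 3.00: 3.2, 80.8; 5.00: 7.1, 74.2; 8.00: 10.7, 71.8; 12.0: 13.6, 68.6

(each reading ± 1 percentage point)

- at the start none of the gas phase is in solution

1. the product standing at 12 h, as a percentage of the starting material charged
2. concentration of dissolved gas in solution at 6.0 h, in percent of saturation
3. the change that raises the amount of product at 12 h, in percent of the starting material charged most ("none" if none brings more than 2 percentage points) (Wednesday's / Sunday's / none)
4. amount of product at 12 h, in percent of the starting material charged, after Wednesday's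

- Wednesday's: doubling the saturation concentration of gas phase, all else as stated
- Sunday's: doubling the transfer coefficient of the gas phase, all else as stated

Two extremes can be reckoned in the head. If gas reacted as fast as it entered, with supply as the rate-limiting step, both runs would make the same molar amount, so the noon flask at 12 h would stand at 6.80 %, half of the midnight reading. If the solution stood saturated in both runs, the step would be pseudo-first-order in starting material, the percentages would coincide, and the noon flask would stand level with the midnight reading of 13.6 %.

At 5.00 h the noon run read 7.0 % and the midnight run 7.1 %, level within the scatter, although their turnovers were 0.729 and 0.370. So I placed the noon flask beside the second extreme and committed to about 13.6 %.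

The forecast gave 14.5 %, higher than my figure, with 90 % of saturation at 6.0 h, Wednesday's change as the best and 24 % of product after it, holding that “the gas stays near saturation”.

    starting material ⇌ dormant form (K = 0.240, k = 4.20 × 10⁻⁵ /s)
    gas phase ⇌ dissolved gas, rate k2*(csat - [dissolved gas]) (kL = 1.90 × 10⁻⁴ /s)
    starting material + dissolved gas ⇌ product (K = 100 /M, k = 0.00160 /M/s)

The noon flask gave 13.4 %, which is 1.40 turnovers, with Wednesday's best at 24.9 %. Its dissolved gas stood at 79.2 % of saturation at 6.0 h, lower than the forecast's 90 %. The neighbour flask charged with 0.20 M of starting material has a filling a quarter of f, so its 9.01 % of product is 3.75 turnovers by 12 h, and its dissolved gas stood at 0.00279 M, against 0.00410 M in the noon flask.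

(The numbers in the tables are simulated for an exercise, and the scatter is random.)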